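## Retrosynthetic overview

- The target is reached by aryl desilylation and a late oxidation of a hydroxymethyl group; before that, a core acid is joined by Steglich esterification to silyl-protected hydroxytyrosol.
- The core acid comes from KOH/MeI opening and oxidation of a trans-3,4-disubstituted δ-lactone. The lactone relays the allylic stereocentre to the neighbouring carbon by trans-hydroxymethylation of its enolate.
- Key C–C bond (allylic CH to alkenyl carbon): palladium-catalysed enantioselective reductive Heck coupling of a Z-alkenyl iodide (from crotonaldehyde) with 5,6-dihydro-2H-pyran-2-one.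
- Protected hydroxytyrosol comes from catechol by bromination, silylation, palladium/zinc-enolate coupling with ethyl bromoacetate, and reduction.
- Rings: the target has none besides the arene. The temporary δ-lactone is closed by metathesis (step 4) and opened in step 8; the dioxolane is only a protecting group.

## Assumptions

- The CH flanked by CHO and CO2Me (C2 of the pentanedioate) is a 1,3-dicarbonyl methine that equilibrates through its enol in protic, acidic or basic media. It is therefore carried as a stable CH(CH2O–) centre until step 16. Steps 16 and 17 and the isolation are run cold, base-free and without silica chromatography, and the product is stored cold in aprotic solvent.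
- In step 5 the ligand is defined as the enantiomer that gives the 4S product.

## Route

**Step 1**
Reactants: 1 (E)-but-2-enal (crotonaldehyde)
Product: 2 (Z)-2-iodobut-2-enal
Conditions: I2, K2CO3, DMAP (0.2 equiv), THF/H2O (1:1), rt
Reagents that add atoms: iodine, [I][I]
Why: DMAP adds in conjugate fashion, the enolate is iodinated and DMAP is expelled (Baylis–Hillman-type α-iodination of an enal); the product keeps CHO trans to CH3, so iodine is cis to CH3 (Z), which is the geometry the ethylidene of the target needs.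

**Step 2**
Reactants: 2 (Z)-2-iodobut-2-enal
Product: 3 2-[(1Z)-1-iodoprop-1-en-1-yl]-1,3-dioxolane
Conditions: HOCH2CH2OH, PPTS (cat.), benzene, reflux (Dean–Stark)
Reagents that add atoms: ethylene glycol, OCCO
Why: Acid-catalysed acetalisation with azeotropic removal of water masks the aldehyde for the organometallic and enolate steps; the C=C geometry is not touched.

**Step 3**
Reactants: 4 but-3-en-1-ol; 5 prop-2-enoyl chloride (acryloyl chloride)
Product: 6 but-3-en-1-yl prop-2-enoate
Conditions: Et3N, DMAP (cat.), CH2Cl2, 0 °C → rt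
Reagents that add atoms: none
Why: Base-mediated O-acylation of a primary alcohol by an acid chloride (nucleophilic acyl substitution).

**Step 4**
Reactants: 6 but-3-en-1-yl prop-2-enoate
Product: 7 5,6-dihydro-2H-pyran-2-one
Conditions: second-generation Grubbs catalyst RuCl2(=CHPh)(PCy3)(H2IMes) (2 mol %), CH2Cl2 (0.01 M), 40 °C
Reagents that add atoms: none
Why: Ring-closing olefin metathesis of the acrylate/terminal alkene pair, driven by loss of ethene, closes the six-membered α,β-unsaturated lactone.

**Step 5**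
Reactants: 3 2-[(1Z)-1-iodoprop-1-en-1-yl]-1,3-dioxolane; 7 5,6-dihydro-2H-pyran-2-one (2 equiv)
Product: 8 (4S)-4-[(1E)-1-(1,3-dioxolan-2-yl)prop-1-en-1-yl]oxan-2-one
Conditions: Pd(OAc)2 (5 mol %), the appropriate enantiomer of t-Bu-PHOX [4-tert-butyl-2-(2-diphenylphosphinophenyl)-4,5-dihydrooxazole] (7.5 mol %), HCO2Na (2 equiv), DMF/H2O (10:1), 45 °C
Reagents that add atoms: none
Why: Proposed new method: an enantioselective intermolecular reductive Heck coupling of an alkenyl iodide with an α,β-unsaturated δ-lactone. Zerovalent palladium (from Pd(OAc)2 and formate) inserts into the C–I bond with retention of the alkene geometry; iodide dissociates in the aqueous polar medium to give a cationic alkenylpalladium held in the chiral P,N pocket; syn-carbopalladation of 7 delivers the alkenyl group to C4 (β) and palladium to C3 (α) in the enantio-determining step, which sets the 4S centre; the only hydrogen left on C4 is anti to palladium, so β-hydride elimination is blocked and the palladium enolate is reduced by formate (decarboxylation to Pd–H, then C–H reductive elimination), releasing 8 and zerovalent palladium. The closest known reactions are the racemic formate-mediated reductive Heck (hydroalkenylation and hydroarylation) of enones and butenolides, and the enantioselective intermolecular Heck and reductive Heck reactions of aryl or alkenyl electrophiles with cyclic alkenes.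

**Step 6**
Reactants: 8 (4S)-4-[(1E)-1-(1,3-dioxolan-2-yl)prop-1-en-1-yl]oxan-2-one
Product: 10 (3S,4S)-4-[(1E)-1-(1,3-dioxolan-2-yl)prop-1-en-1-yl]-3-(hydroxymethyl)oxan-2-one, via lithium lactone enolate 9 (not isolated)
Conditions: LiN(i-Pr)2 (1.1 equiv), THF, −78 °C; CH2O (monomeric gas), −78 → −40 °C; AcOH quench at −78 °C
Reagents that add atoms: formaldehyde, C=O
Why: Aldol addition of the lithium lactone enolate to formaldehyde; the electrophile enters anti to the C4 alkenyl group of the half-chair enolate, giving the 3,4-trans lactone, so the later CH(CHO)CO2Me carbon is fixed as a configurationally stable (3S) CH(CH2OH) centre.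

**Step 7**
Reactants: 10 (3S,4S)-4-[(1E)-1-(1,3-dioxolan-2-yl)prop-1-en-1-yl]-3-(hydroxymethyl)oxan-2-one
Product: 11 (3S,4S)-4-[(1E)-1-(1,3-dioxolan-2-yl)prop-1-en-1-yl]-3-{[(triethylsilyl)oxy]methyl}oxan-2-one
Conditions: Et3SiCl, imidazole, CH2Cl2, 0 °C
Reagents that add atoms: chlorotriethylsilane, CC[Si](Cl)(CC)CC
Why: Imidazole-assisted silylation of the primary alcohol blocks retro-aldol, dehydration and relactonisation pathways in the following steps.

**Step 8**
Reactants: 11 (3S,4S)-4-[(1E)-1-(1,3-dioxolan-2-yl)prop-1-en-1-yl]-3-{[(triethylsilyl)oxy]methyl}oxan-2-one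
Product: 13 methyl (2S,3S)-3-[(1E)-1-(1,3-dioxolan-2-yl)prop-1-en-1-yl]-5-hydroxy-2-{[(triethylsilyl)oxy]methyl}pentanoate, via potassium hydroxy carboxylate 12 (not isolated)
Conditions: KOH (1.0 equiv), THF/H2O, 0 °C; evaporate (toluene azeotrope); MeI, DMF, rt; used crude
Reagents that add atoms: potassium hydroxide, [K+].[OH-]; iodomethane, IC
Why: Lactone saponification followed by SN2 O-methylation of the carboxylate turns the lactone carbonyl into the methyl ester and frees the distal CH2OH; the carboxylate α-centre cannot enolise under these conditions, so both stereocentres are kept.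

**Step 9**
Reactants: 13 methyl (2S,3S)-3-[(1E)-1-(1,3-dioxolan-2-yl)prop-1-en-1-yl]-5-hydroxy-2-{[(triethylsilyl)oxy]methyl}pentanoate
Product: 14 (3S,4S)-3-[(1E)-1-(1,3-dioxolan-2-yl)prop-1-en-1-yl]-5-methoxy-5-oxo-4-{[(triethylsilyl)oxy]methyl}pentanoic acid
Conditions: TEMPO (7 mol %), NaClO2 (2 equiv), NaOCl (2 mol %), MeCN/phosphate buffer pH 6.7, 35 °C
Reagents that add atoms: sodium chlorite, [Na+].[O-]Cl=O
Why: TEMPO/chlorite oxidation (Anelli-type alcohol oxidation followed by Pinnick-type aldehyde oxidation) takes the primary alcohol to the acid at pH 6.7, where the dioxolane, the silyl ether and the trisubstituted alkene survive.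

**Step 10**
Reactants: 15 benzene-1,2-diol (catechol)
Product: 16 4-bromobenzene-1,2-diol
Conditions: NBS (1.0 equiv), HBF4·OEt2, MeCN, −30 °C → rt
Reagents that add atoms: N-bromosuccinimide, O=C1CCC(=O)N1Br
Why: Electrophilic aromatic substitution; acid-activated NBS brominates para to one hydroxyl (position 4).

**Step 11**
Reactants: 16 4-bromobenzene-1,2-diol
Product: 17 4-bromo-1,2-bis[(tert-butyldimethylsilyl)oxy]benzene
Conditions: t-BuMe2SiCl (2.4 equiv), imidazole, DMF, rt
Reagents that add atoms: tert-butyl(chloro)dimethylsilane, CC(C)(C)[Si](C)(C)Cl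
Why: Imidazole-mediated O-silylation of both phenols gives a catechol protection that is removable with fluoride at the end.

**Step 12**
Reactants: 17 4-bromo-1,2-bis[(tert-butyldimethylsilyl)oxy]benzene; 18 ethyl bromoacetate
Product: 20 ethyl 2-{3,4-bis[(tert-butyldimethylsilyl)oxy]phenyl}acetate, via ethoxycarbonylmethylzinc bromide 19 (not isolated)
Conditions: Zn dust (Me3SiCl-activated), THF, rt; then 17, Pd(dba)2 (2 mol %), P(t-Bu)3 (2 mol %), THF, rt
Reagents that add atoms: none
Why: Zinc insertion gives the Reformatsky reagent, which cross-couples with the aryl bromide under palladium catalysis (Negishi-type α-arylation of a zinc ester enolate); no base is present, so the aryl silyl ethers survive.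

**Step 13**
Reactants: 20 ethyl 2-{3,4-bis[(tert-butyldimethylsilyl)oxy]phenyl}acetate
Product: 21 2-{3,4-bis[(tert-butyldimethylsilyl)oxy]phenyl}ethan-1-ol
Conditions: i-Bu2AlH (2.5 equiv), CH2Cl2, −78 → 0 °C; aq. potassium sodium tartrate
Reagents that add atoms: none
Why: Hydride reduction of the ester to the primary alcohol; aryl silyl ethers are inert to i-Bu2AlH at low temperature.

**Step 14**
Reactants: 14 (3S,4S)-3-[(1E)-1-(1,3-dioxolan-2-yl)prop-1-en-1-yl]-5-methoxy-5-oxo-4-{[(triethylsilyl)oxy]methyl}pentanoic acid; 21 2-{3,4-bis[(tert-butyldimethylsilyl)oxy]phenyl}ethan-1-ol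
Product: 22 5-(2-{3,4-bis[(tert-butyldimethylsilyl)oxy]phenyl}ethyl) 1-methyl (2S,3S)-3-[(1E)-1-(1,3-dioxolan-2-yl)prop-1-en-1-yl]-2-{[(triethylsilyl)oxy]methyl}pentanedioate
Conditions: N,N'-dicyclohexylcarbodiimide, DMAP (cat.), CH2Cl2, 0 °C → rt
Reagents that add atoms: none
Why: Steglich esterification (carbodiimide activation, DMAP acyl transfer) joins the two fragments under neutral conditions without touching either stereocentre.

**Step 15**
Reactants: 22 the fully protected diester from step 14
Product: 23 5-(2-{3,4-bis[(tert-butyldimethylsilyl)oxy]phenyl}ethyl) 1-methyl (2S,3S)-2-(hydroxymethyl)-3-[(2E)-1-oxobut-2-en-2-yl]pentanedioate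
Conditions: PPTS (0.2 equiv), acetone/H2O (10:1), 40 °C; used without chromatography
Reagents that add atoms: water, O
Why: Mild acid-catalysed hydrolysis cleaves the alkyl triethylsilyl ether and the allylic dioxolane (transacetalisation), while the more acid-stable aryl tert-butyldimethylsilyl ethers remain; the E-enal is the thermodynamic geometry.

**Step 16**
Reactants: 23 the hydroxy enal from step 15
Product: 24 5-(2-{3,4-bis[(tert-butyldimethylsilyl)oxy]phenyl}ethyl) 1-methyl (2S,3S)-2-formyl-3-[(2E)-1-oxobut-2-en-2-yl]pentanedioate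
Conditions: Dess–Martin periodinane (1.5 equiv), CH2Cl2, 0 °C; diluted with pentane/Et2O, filtered through Celite, no aqueous wash
Reagents that add atoms: none
Why: Dess–Martin oxidation of the primary alcohol under base-free conditions unveils the formyl group; the (2S) centre was set in step 6 and is not deprotonated because no base or aqueous wash is used.

**Step 17**
Reactants: 24 the bis-silylated dialdehyde from step 16
Product: 25 5-[2-(3,4-dihydroxyphenyl)ethyl] 1-methyl (2S,3S)-2-formyl-3-[(2E)-1-oxobut-2-en-2-yl]pentanedioate (CNP0181936.1)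
Conditions: HF·pyridine (excess), THF, 0 °C; volatiles removed cold, no silica
Reagents that add atoms: none
Why: Fluoride-induced cleavage of the two aryl Si–O bonds under weakly acidic, base-free conditions at 0 °C releases the catechol without touching the esters, the enal or the formyl ester centre.

## Compound list

1 | (E)-but-2-enal | C/C=C/C=O | starting material
2 | (Z)-2-iodobut-2-enal | C/C=C(\I)C=O | intermediate
3 | 2-[(1Z)-1-iodoprop-1-en-1-yl]-1,3-dioxolane | C/C=C(\I)C1OCCO1 | intermediate
4 | but-3-en-1-ol | C=CCCO | starting material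
5 | prop-2-enoyl chloride | C=CC(=O)Cl | starting material
6 | but-3-en-1-yl prop-2-enoate | C=CCCOC(=O)C=C | intermediate
7 | 5,6-dihydro-2H-pyran-2-one | O=C1C=CCCO1 | intermediate
8 | (4S)-4-[(1E)-1-(1,3-dioxolan-2-yl)prop-1-en-1-yl]oxan-2-one | C/C=C(/C1OCCO1)[C@H]2CCOC(=O)C2 | intermediate
9 | lithium (4S)-4-[(1E)-1-(1,3-dioxolan-2-yl)prop-1-en-1-yl]-5,6-dihydro-4H-pyran-2-olate | C/C=C(/C1OCCO1)[C@H]2CCOC([O-])=C2.[Li+] | intermediate
10 | (3S,4S)-4-[(1E)-1-(1,3-dioxolan-2-yl)prop-1-en-1-yl]-3-(hydroxymethyl)oxan-2-one | C/C=C(/C1OCCO1)[C@H]2CCOC(=O)[C@@H]2CO | intermediate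
11 | (3S,4S)-4-[(1E)-1-(1,3-dioxolan-2-yl)prop-1-en-1-yl]-3-{[(triethylsilyl)oxy]methyl}oxan-2-one | C/C=C(/C1OCCO1)[C@H]2CCOC(=O)[C@@H]2CO[Si](CC)(CC)CC | intermediate
12 | potassium (2S,3S)-3-[(1E)-1-(1,3-dioxolan-2-yl)prop-1-en-1-yl]-5-hydroxy-2-{[(triethylsilyl)oxy]methyl}pentanoate | C/C=C(/C1OCCO1)[C@@H](CCO)[C@@H](CO[Si](CC)(CC)CC)C(=O)[O-].[K+] | intermediate
13 | methyl (2S,3S)-3-[(1E)-1-(1,3-dioxolan-2-yl)prop-1-en-1-yl]-5-hydroxy-2-{[(triethylsilyl)oxy]methyl}pentanoate | C/C=C(/C1OCCO1)[C@@H](CCO)[C@@H](CO[Si](CC)(CC)CC)C(=O)OC | intermediate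
14 | (3S,4S)-3-[(1E)-1-(1,3-dioxolan-2-yl)prop-1-en-1-yl]-5-methoxy-5-oxo-4-{[(triethylsilyl)oxy]methyl}pentanoic acid | C/C=C(/C1OCCO1)[C@@H](CC(=O)O)[C@@H](CO[Si](CC)(CC)CC)C(=O)OC | intermediate
15 | benzene-1,2-diol | Oc1ccccc1O | starting material
16 | 4-bromobenzene-1,2-diol | Oc1ccc(Br)cc1O | intermediate
17 | 4-bromo-1,2-bis[(tert-butyldimethylsilyl)oxy]benzene | Brc1ccc(O[Si](C)(C)C(C)(C)C)c(O[Si](C)(C)C(C)(C)C)c1 | intermediate
18 | ethyl bromoacetate | BrCC(=O)OCC | starting material
19 | (2-ethoxy-2-oxoethyl)zinc bromide | CCOC(=O)C[Zn]Br | intermediate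
20 | ethyl 2-{3,4-bis[(tert-butyldimethylsilyl)oxy]phenyl}acetate | CCOC(=O)Cc1ccc(O[Si](C)(C)C(C)(C)C)c(O[Si](C)(C)C(C)(C)C)c1 | intermediate
21 | 2-{3,4-bis[(tert-butyldimethylsilyl)oxy]phenyl}ethan-1-ol | OCCc1ccc(O[Si](C)(C)C(C)(C)C)c(O[Si](C)(C)C(C)(C)C)c1 | intermediate
22 | 5-(2-{3,4-bis[(tert-butyldimethylsilyl)oxy]phenyl}ethyl) 1-methyl (2S,3S)-3-[(1E)-1-(1,3-dioxolan-2-yl)prop-1-en-1-yl]-2-{[(triethylsilyl)oxy]methyl}pentanedioate | C/C=C(/C1OCCO1)[C@@H](CC(=O)OCCc2ccc(O[Si](C)(C)C(C)(C)C)c(O[Si](C)(C)C(C)(C)C)c2)[C@@H](CO[Si](CC)(CC)CC)C(=O)OC | intermediate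
23 | 5-(2-{3,4-bis[(tert-butyldimethylsilyl)oxy]phenyl}ethyl) 1-methyl (2S,3S)-2-(hydroxymethyl)-3-[(2E)-1-oxobut-2-en-2-yl]pentanedioate | C/C=C(/C=O)[C@@H](CC(=O)OCCc1ccc(O[Si](C)(C)C(C)(C)C)c(O[Si](C)(C)C(C)(C)C)c1)[C@@H](CO)C(=O)OC | intermediate
24 | 5-(2-{3,4-bis[(tert-butyldimethylsilyl)oxy]phenyl}ethyl) 1-methyl (2S,3S)-2-formyl-3-[(2E)-1-oxobut-2-en-2-yl]pentanedioate | C/C=C(/C=O)[C@@H](CC(=O)OCCc1ccc(O[Si](C)(C)C(C)(C)C)c(O[Si](C)(C)C(C)(C)C)c1)[C@@H](C=O)C(=O)OC | intermediate
25 | 5-[2-(3,4-dihydroxyphenyl)ethyl] 1-methyl (2S,3S)-2-formyl-3-[(2E)-1-oxobut-2-en-2-yl]pentanedioate | C/C=C(/C=O)[C@@H](CC(=O)OCCc1ccc(O)c(O)c1)[C@@H](C=O)C(=O)OC | target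

## Step count and risks

Total step count: 17.
Longest linear sequence: 11 steps (steps 1, 2, 5–9, 14–17; the branch through steps 3 and 4 is equally long), which is 11/17 = 65 % of the total. The hydroxytyrosol branch (steps 10–13) runs in parallel.

The three steps most likely to fail:

**Step 5 (the proposed new coupling).** The hindered alkenylpalladium may be reduced by formate before it inserts, the lactone may be reduced by Pd–H, or the enantioselectivity may be low. The fallback uses known chemistry and sets out from 3. Iodine–lithium exchange (t-BuLi, Et2O, −78 °C) and a quench with 2-isopropoxy-4,4,5,5-tetramethyl-1,3,2-dioxaborolane give, with retention of geometry, 2-[(1E)-1-(1,3-dioxolan-2-yl)prop-1-en-1-yl]-4,4,5,5-tetramethyl-1,3,2-dioxaborolane F1. Its rhodium-catalysed asymmetric 1,4-addition to 7 (Hayashi–Miyaura reaction; [Rh(OH)(cod)]2, (S)-BINAP, dioxane/H2O, 60 °C; monovalent rhodium adds the alkenyl group to the β-carbon) gives 8, where the route is rejoined.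

**Step 16.** The δ-hydroxy enal 23 can sit partly as a six-membered lactol (or as an oxa-Michael adduct), and the lactol would be oxidised to a lactone instead of giving the dialdehyde. The fallback sets out from 23. Luche reduction (NaBH4, CeCl3·7H2O, MeOH, −40 °C) removes the aldehyde and gives 5-(2-{3,4-bis[(tert-butyldimethylsilyl)oxy]phenyl}ethyl) 1-methyl (2S,3S)-3-[(2E)-1-hydroxybut-2-en-2-yl]-2-(hydroxymethyl)pentanedioate F2. Both hydroxyls of this 1,5-diol are then bound to excess Dess–Martin periodinane (4 equiv, CH2Cl2, 0 °C) before any aldehyde exists, so the double oxidation proceeds without a free hydroxy aldehyde and comes back to the route at 24.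

**Step 17.** The formyl ester centre may enolise or epimerise during the fluoride step or the isolation. The fallback changes the order so that the oxidation is the last event, and sets out from 23.
- HF·pyridine (THF, 0 °C) is applied first, while C2 is still a stable CH(CH2OH) centre, and gives 5-[2-(3,4-dihydroxyphenyl)ethyl] 1-methyl (2S,3S)-2-(hydroxymethyl)-3-[(2E)-1-oxobut-2-en-2-yl]pentanedioate F3.
- The catechol is masked in the flask with PhB(OH)2 (1.0 equiv, 4 Å molecular sieves, CH2Cl2) as 1-methyl 5-[2-(2-phenyl-1,3,2-benzodioxaborol-5-yl)ethyl] (2S,3S)-2-(hydroxymethyl)-3-[(2E)-1-oxobut-2-en-2-yl]pentanedioate F4.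
- Dess–Martin oxidation then gives 1-methyl 5-[2-(2-phenyl-1,3,2-benzodioxaborol-5-yl)ethyl] (2S,3S)-2-formyl-3-[(2E)-1-oxobut-2-en-2-yl]pentanedioate F5.
- A cold, neutral aqueous sorbitol wash hydrolyses the boronate and returns to the route at 25.

This transient boronate masking during a Dess–Martin oxidation is untested on this substrate.

## Further compounds

F1 | step 5 | 2-[(1E)-1-(1,3-dioxolan-2-yl)prop-1-en-1-yl]-4,4,5,5-tetramethyl-1,3,2-dioxaborolane | C/C=C(\B1OC(C)(C)C(C)(C)O1)C2OCCO2
F2 | step 16 | 5-(2-{3,4-bis[(tert-butyldimethylsilyl)oxy]phenyl}ethyl) 1-methyl (2S,3S)-3-[(2E)-1-hydroxybut-2-en-2-yl]-2-(hydroxymethyl)pentanedioate | C/C=C(/CO)[C@@H](CC(=O)OCCc1ccc(O[Si](C)(C)C(C)(C)C)c(O[Si](C)(C)C(C)(C)C)c1)[C@@H](CO)C(=O)OC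
F3 | step 17 | 5-[2-(3,4-dihydroxyphenyl)ethyl] 1-methyl (2S,3S)-2-(hydroxymethyl)-3-[(2E)-1-oxobut-2-en-2-yl]pentanedioate | C/C=C(/C=O)[C@@H](CC(=O)OCCc1ccc(O)c(O)c1)[C@@H](CO)C(=O)OC
F4 | step 17 | 1-methyl 5-[2-(2-phenyl-1,3,2-benzodioxaborol-5-yl)ethyl] (2S,3S)-2-(hydroxymethyl)-3-[(2E)-1-oxobut-2-en-2-yl]pentanedioate | C/C=C(/C=O)[C@@H](CC(=O)OCCc1ccc2OB(c3ccccc3)Oc2c1)[C@@H](CO)C(=O)OC
F5 | step 17 | 1-methyl 5-[2-(2-phenyl-1,3,2-benzodioxaborol-5-yl)ethyl] (2S,3S)-2-formyl-3-[(2E)-1-oxobut-2-en-2-yl]pentanedioate | C/C=C(/C=O)[C@@H](CC(=O)OCCc1ccc2OB(c3ccccc3)Oc2c1)[C@@H](C=O)C(=O)OC
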